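**Retrosynthetic overview**

- The target acid 21 comes from silyl ether 19 by desilylation and ester hydrolysis; ring B, already carrying its keto ester, is kept throughout.
- 19 is disconnected by a thermal cyclobutenone/siloxyalkyne benzannulation into cyclobutenone 11 and (triisopropylsilyloxy)ethyne 14. Bonds C5–C4 and C2–C3 are new, C5–C6 is re-formed, and ring A closes.
- The feature used is ring A itself: its C5 hydroxyl sits ortho to the ether carbon C6 and meta to the C3 oxygen, with C4–H between them. A vinylketene (C5, C2, C1, C6, aryloxy on C6) and an oxygenated ethyne (C4, C3) deliver exactly this pattern.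
- 11 comes from a keteniminium–alkyne [2+2] cycloaddition of aryloxyacetamide 7 with hept-1-yne. 7 comes from methyl 2,4,6-trihydroxybenzoate by methylation, monotriflation, O-alkylation and carbonylative Negishi coupling.
- Ring order: ring B is bought; the four-membered ring is made in step 5 and consumed; ring A is made last, in step 7.

Key step: step 7

Assumption: the open keto acid as drawn is taken as the target; its ring–chain equilibrium with the 3-butyl-3-hydroxyphthalide (lactol) form is not controlled.

**Route**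

Step 1
Reactants: 1 methyl 2,4,6-trihydroxybenzoate
Product: 2 methyl 2,6-dihydroxy-4-methoxybenzoate
Conditions: Me2SO4 (1.0 equiv), K2CO3 (1.0 equiv), acetone, 0 °C → rt
Reagents that add atoms: dimethyl sulfate, COS(=O)(=O)OC
Why: Williamson O-methylation; the 4-hydroxyl is the most acidic (para to the ester) and the only one not held in a hydrogen bond to the ester, so one equivalent of base and methylating agent should select it.

Step 2
Reactants: 2 methyl 2,6-dihydroxy-4-methoxybenzoate
Product: 3 methyl 2-hydroxy-4-methoxy-6-{[(trifluoromethyl)sulfonyl]oxy}benzoate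
Conditions: Tf2O (1.05 equiv), pyridine, CH2Cl2, −40 → 0 °C
Reagents that add atoms: trifluoromethanesulfonic anhydride, O=S(=O)(OS(=O)(=O)C(F)(F)F)C(F)(F)F
Why: Desymmetrising sulfonylation; the two ortho phenols are equivalent, and after the first triflation the ring is deactivated and the remaining phenol is locked in a hydrogen bond to the ester carbonyl, so the reaction should stop at the monotriflate.

Step 3
Reactants: 3 methyl 2-hydroxy-4-methoxy-6-{[(trifluoromethyl)sulfonyl]oxy}benzoate; 4 2-chloro-N,N-dimethylacetamide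
Product: 5 methyl 2-[2-(dimethylamino)-2-oxoethoxy]-4-methoxy-6-{[(trifluoromethyl)sulfonyl]oxy}benzoate
Conditions: K2CO3 (1.5 equiv), KI (10 mol %), acetone, reflux
Reagents that add atoms: none
Why: Williamson etherification; the phenoxide displaces halide from the α-haloamide by SN2 (through the iodide formed in situ), carbonate leaves the aryl triflate intact, and the amide α-hydrogens are too weakly acidic for condensation onto the neighbouring ester.

Step 4
Reactants: 5 methyl 2-[2-(dimethylamino)-2-oxoethoxy]-4-methoxy-6-{[(trifluoromethyl)sulfonyl]oxy}benzoate; 6 butylzinc bromide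
Product: 7 methyl 2-[2-(dimethylamino)-2-oxoethoxy]-4-methoxy-6-pentanoylbenzoate
Conditions: BuZnBr (1.5 equiv), CO (3 atm), PdCl2(dppf) (5 mol %), LiCl, THF/NMP, 50 °C
Reagents that add atoms: carbon monoxide, [C-]#[O+]
Why: Carbonylative Negishi coupling; zerovalent palladium inserts into the aryl–OTf bond, CO insertion (favoured over direct butyl transfer at this ester-flanked position and by CO pressure) gives the aroylpalladium species, and transmetallation with the alkylzinc halide and reductive elimination give the aryl butyl ketone, while the ester, the amide and the product ketone are inert to the zinc reagent.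

Step 5
Reactants: 7 methyl 2-[2-(dimethylamino)-2-oxoethoxy]-4-methoxy-6-pentanoylbenzoate; 8 hept-1-yne
Product: 11 methyl 4-methoxy-2-[(4-oxo-2-pentylcyclobut-2-en-1-yl)oxy]-6-pentanoylbenzoate (racemic), via keteniminium triflate 9 (not isolated), via cyclobuteniminium triflate 10 (not isolated)
Conditions: Tf2O (1.05 equiv), ClCH2CH2Cl, −20 °C; then hept-1-yne (5 equiv), 2,4,6-collidine (1.2 equiv), 0 → 60 °C; then H2O, rt
Reagents that add atoms: water, O
Why: Keteniminium–alkyne [2+2] cycloaddition; O-triflation of the tertiary amide (the most nucleophilic carbonyl group present) and loss of triflic acid to collidine give aryloxyketeniminium ion 9, the terminal carbon of hept-1-yne attacks its central carbon and the vinyl cation closes on the aryloxy-bearing carbon, so that hydrolysis of 10 gives the 3-pentyl-4-aryloxy regioisomer, whose single stereocentre is formed racemic and is lost in step 7.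

Step 6
Reactants: 12 ethyl dibromoacetate
Product: 14 (triisopropylsilyloxy)ethyne, via lithium ethynolate 13 (not isolated)
Conditions: t-BuLi (4.0 equiv), THF, −78 → 0 °C; then i-Pr3SiOTf (2.2 equiv), −78 °C → rt
Reagents that add atoms: triisopropylsilyl trifluoromethanesulfonate, CC(C)[Si](OS(=O)(=O)C(F)(F)F)(C(C)C)C(C)C
Why: Ynolate formation by ester-dianion cleavage followed by O-silylation; two bromine–lithium exchanges give a β-lithiated ester enolate that expels lithium ethoxide to form ynolate 13, and the bulky, hard silyl triflate silylates ynolates at oxygen (the second equivalent caps the ethoxide).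

Step 7
Reactants: 11 methyl 4-methoxy-2-[(4-oxo-2-pentylcyclobut-2-en-1-yl)oxy]-6-pentanoylbenzoate; 14 (triisopropylsilyloxy)ethyne
Product: 19 methyl 2-[2-hydroxy-6-pentyl-4-(triisopropylsilyloxy)phenoxy]-4-methoxy-6-pentanoylbenzoate, via aryloxy vinylketene 15 (not isolated), via alkenyl siloxycyclobutenone 16 (not isolated), via dienylketene 17 (not isolated), via cyclohexadienone 18 (not isolated)
Conditions: 14 (2.5 equiv), toluene (0.1 M), argon, 80 °C, then 110 °C
Reagents that add atoms: none
Why: Heating opens 11 by conrotatory 4π electrocyclic ring opening, the aryloxy group rotating outward, to vinylketene 15; its ketene C=C adds the siloxyalkyne in a [2+2] cycloaddition (C5–C4 and C2–C3), 16 opens again (reversibly, until the alkenyl group has turned inward) to dienylketene 17, and 17 closes to 18, which tautomerises to the phenol. The closest known reaction is the Danheiser benzannulation of cyclobutenones with siloxyalkynes, here applied to a cyclobutenone carrying an aryloxy group at its sp3 carbon. Ring A closes by a thermal disrotatory 6π electrocyclization that re-forms C5–C6, followed by enolization. No stereocentre is created: the racemic centre of 11 and the sp3 centres of 16 and 18 disappear on aromatization. The step needs regiocontrol, which the polarization of the siloxyalkyne should secure (its nucleophilic CH terminus bonds to the ketene carbonyl carbon C5, so the siloxy carbon becomes C3 and C4 stays unsubstituted), and chemoselectivity, which follows from the absence of any reagent, so the keto ester of ring B is untouched. The excess of 14 should keep the phenol formed from being acylated by 15.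

Step 8
Reactants: 19 methyl 2-[2-hydroxy-6-pentyl-4-(triisopropylsilyloxy)phenoxy]-4-methoxy-6-pentanoylbenzoate
Product: 20 methyl 2-(2,4-dihydroxy-6-pentylphenoxy)-4-methoxy-6-pentanoylbenzoate
Conditions: Bu4NF (1.2 equiv), AcOH (1.2 equiv), THF, 0 °C
Reagents that add atoms: none
Why: Fluoride-mediated cleavage of the aryl silyl ether (Si–F bond formation), buffered with acetic acid so that the electron-rich ring A is not exposed as a phenoxide and the ester is not attacked.

Step 9
Reactants: 20 methyl 2-(2,4-dihydroxy-6-pentylphenoxy)-4-methoxy-6-pentanoylbenzoate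
Product: 21 2-(2,4-dihydroxy-6-pentylphenoxy)-4-methoxy-6-pentanoylbenzoic acid (target)
Conditions: LiOH (aq, 5 equiv), THF/MeOH, degassed, argon, rt → 40 °C; then 1 M HCl to pH 3
Reagents that add atoms: lithium hydroxide, [Li+].[OH-]
Why: Saponification with neighbouring-group assistance; hydroxide adds to the ortho ketone and the resulting alkoxide attacks the hindered ester (through the hydroxyphthalide), releasing methoxide and the keto carboxylate, any seven-membered lactone between the C5 phenol and the ester being opened under the same conditions, and acidification gives the acid.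

**Compound list**

1 | methyl 2,4,6-trihydroxybenzoate | COC(=O)c1c(O)cc(O)cc1O | starting material
2 | methyl 2,6-dihydroxy-4-methoxybenzoate | COC(=O)c1c(O)cc(OC)cc1O | intermediate
3 | methyl 2-hydroxy-4-methoxy-6-{[(trifluoromethyl)sulfonyl]oxy}benzoate | COC(=O)c1c(O)cc(OC)cc1OS(=O)(=O)C(F)(F)F | intermediate
4 | 2-chloro-N,N-dimethylacetamide | CN(C)C(=O)CCl | starting material
5 | methyl 2-[2-(dimethylamino)-2-oxoethoxy]-4-methoxy-6-{[(trifluoromethyl)sulfonyl]oxy}benzoate | COC(=O)c1c(OCC(=O)N(C)C)cc(OC)cc1OS(=O)(=O)C(F)(F)F | intermediate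
6 | butylzinc bromide | CCCC[Zn]Br | starting material
7 | methyl 2-[2-(dimethylamino)-2-oxoethoxy]-4-methoxy-6-pentanoylbenzoate | CCCCC(=O)c1cc(OC)cc(OCC(=O)N(C)C)c1C(=O)OC | intermediate
8 | hept-1-yne | CCCCCC#C | starting material
9 | N-{2-[5-methoxy-2-(methoxycarbonyl)-3-pentanoylphenoxy]ethenylidene}-N-methylmethanaminium trifluoromethanesulfonate (keteniminium triflate) | C[N+](C)=C=COc1cc(OC)cc(C(=O)CCCC)c1C(=O)OC.[O-]S(=O)(=O)C(F)(F)F | intermediate (not isolated)
10 | N-{4-[5-methoxy-2-(methoxycarbonyl)-3-pentanoylphenoxy]-3-pentylcyclobut-2-en-1-ylidene}-N-methylmethanaminium trifluoromethanesulfonate (cyclobuteniminium triflate, racemic) | CCCCCC1=CC(=[N+](C)C)C1Oc1cc(OC)cc(C(=O)CCCC)c1C(=O)OC.[O-]S(=O)(=O)C(F)(F)F | intermediate (not isolated)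
11 | methyl 4-methoxy-2-[(4-oxo-2-pentylcyclobut-2-en-1-yl)oxy]-6-pentanoylbenzoate (racemic) | CCCCCC1=CC(=O)C1Oc1cc(OC)cc(C(=O)CCCC)c1C(=O)OC | intermediate
12 | ethyl dibromoacetate | CCOC(=O)C(Br)Br | starting material
13 | lithium ethynolate | [Li+].[O-]C#C | intermediate (not isolated)
14 | (triisopropylsilyloxy)ethyne | C#CO[Si](C(C)C)(C(C)C)C(C)C | intermediate
15 | methyl 4-methoxy-2-{[(1E)-4-oxo-2-pentylbuta-1,3-dien-1-yl]oxy}-6-pentanoylbenzoate (aryloxy vinylketene) | CCCCC/C(C=C=O)=C\Oc1cc(OC)cc(C(=O)CCCC)c1C(=O)OC | intermediate (not isolated)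
16 | methyl 4-methoxy-2-({(1E)-2-[4-oxo-2-(triisopropylsilyloxy)cyclobut-2-en-1-yl]hept-1-en-1-yl}oxy)-6-pentanoylbenzoate (alkenyl siloxycyclobutenone, racemic) | CCCCC/C(=C\Oc1cc(OC)cc(C(=O)CCCC)c1C(=O)OC)C1C(=O)C=C1O[Si](C(C)C)(C(C)C)C(C)C | intermediate (not isolated)
17 | methyl 4-methoxy-2-{[(1E,3E)-6-oxo-2-pentyl-4-(triisopropylsilyloxy)hexa-1,3,5-trien-1-yl]oxy}-6-pentanoylbenzoate (dienylketene) | O=C=C/C(O[Si](C(C)C)(C(C)C)C(C)C)=C\C(CCCCC)=C\Oc1cc(OC)cc(C(=O)CCCC)c1C(=O)OC | intermediate (not isolated)
18 | methyl 4-methoxy-2-{[6-oxo-2-pentyl-4-(triisopropylsilyloxy)cyclohexa-2,4-dien-1-yl]oxy}-6-pentanoylbenzoate (cyclohexadienone, racemic) | O=C1C=C(O[Si](C(C)C)(C(C)C)C(C)C)C=C(CCCCC)C1Oc1cc(OC)cc(C(=O)CCCC)c1C(=O)OC | intermediate (not isolated)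
19 | methyl 2-[2-hydroxy-6-pentyl-4-(triisopropylsilyloxy)phenoxy]-4-methoxy-6-pentanoylbenzoate | CCCCCc1cc(O[Si](C(C)C)(C(C)C)C(C)C)cc(O)c1Oc1cc(OC)cc(C(=O)CCCC)c1C(=O)OC | intermediate
20 | methyl 2-(2,4-dihydroxy-6-pentylphenoxy)-4-methoxy-6-pentanoylbenzoate | CCCCCc1cc(O)cc(O)c1Oc1cc(OC)cc(C(=O)CCCC)c1C(=O)OC | intermediate
21 | 2-(2,4-dihydroxy-6-pentylphenoxy)-4-methoxy-6-pentanoylbenzoic acid | CCCCCc1cc(O)cc(O)c1Oc1cc(OC)cc(C(=O)CCCC)c1C(=O)O | target

**Step count**

Total: 9 steps. Longest linear sequence: 8 steps (steps 1–5 and 7–9); the alkyne branch is step 6.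

**Steps most likely to fail**

1. Step 7. The aryloxy vinylketene may be diverted before bimolecular capture (dimerisation, acylation of the phenol already formed), or the cascade may stall at the alkenylcyclobutenone stage because the alkenyl group has to rotate inward in the second ring opening.
Fallback, setting out from 3 and rejoining at 20: the diaryl ether is made by cross-coupling and ring A is taken from olivetol. Carbonylative Negishi coupling of 3 under the conditions of step 4, with one further equivalent of BuZnBr for the phenol, should give methyl 2-hydroxy-4-methoxy-6-pentanoylbenzoate F1, and Tf2O/pyridine then gives methyl 4-methoxy-2-pentanoyl-6-{[(trifluoromethyl)sulfonyl]oxy}benzoate F2. Olivetol (5-pentylbenzene-1,3-diol, commercial) is benzylated (BnBr, K2CO3, DMF) to 1,3-bis(benzyloxy)-5-pentylbenzene F3. Vilsmeier formylation (POCl3, DMF) at the position para to one benzyloxy group gives 2,4-bis(benzyloxy)-6-pentylbenzaldehyde F4. Baeyer–Villiger oxidation with mCPBA gives 2,4-bis(benzyloxy)-6-pentylphenyl formate F5, which K2CO3/MeOH cleaves to 2,4-bis(benzyloxy)-6-pentylphenol F6. Pd-catalysed C–O cross-coupling of F2 with F6 (Buchwald–Hartwig etherification: Pd(OAc)2, t-BuXPhos, K3PO4, toluene, 100 °C), helped by the ortho ester of F2, gives methyl 2-[2,4-bis(benzyloxy)-6-pentylphenoxy]-4-methoxy-6-pentanoylbenzoate F7. Hydrogenolysis (H2, Pd/C, EtOAc, rt) then gives 20.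

2. Step 5. The keteniminium ion may be consumed inside the molecule (capture by a ring B carbonyl oxygen or by the arene), or Tf2O may be used up at the aryl ketone, before the slow bimolecular cycloaddition with an unactivated alkyne takes place.
Fallback, setting out from 3 and rejoining at 15 in the flask of step 7 (11 is bypassed; no keteniminium ion is involved). Alkylation of 3 with 1-bromoheptan-2-one (K2CO3, acetone) should give methyl 4-methoxy-2-[(2-oxoheptyl)oxy]-6-{[(trifluoromethyl)sulfonyl]oxy}benzoate F8. Horner–Wadsworth–Emmons olefination of its only ketone with tert-butyl diethylphosphonoacetate (NaH, THF) gives methyl 2-{[2-(2-tert-butoxy-2-oxoethylidene)heptyl]oxy}-4-methoxy-6-{[(trifluoromethyl)sulfonyl]oxy}benzoate F9 as an E/Z mixture. The carbonylative Negishi coupling of step 4 gives methyl 2-{[2-(2-tert-butoxy-2-oxoethylidene)heptyl]oxy}-4-methoxy-6-pentanoylbenzoate F10. CF3CO2H in CH2Cl2 gives 3-{[5-methoxy-2-(methoxycarbonyl)-3-pentanoylphenoxy]methyl}oct-2-enoic acid F11, and (COCl)2 with catalytic DMF gives 3-{[5-methoxy-2-(methoxycarbonyl)-3-pentanoylphenoxy]methyl}oct-2-enoyl chloride F12. Slow addition of F12 to Et3N and 14 in toluene at 80 °C should cause 1,4-dehydrochlorination at the oxygen-bearing γ-carbon (the more acidic of the two γ-positions) and give vinylketene 15 in the presence of its trap, after which the sequence of step 7 leads to 19.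

3. Step 6. The unsubstituted ynolate may be silylated at carbon instead of oxygen (leading to the silylketene), or deprotonation of the dibromo ester may compete with bromine–lithium exchange.
Fallback, setting out from 11 and rejoining at 20: the oxygenated alkyne is changed to an alkoxyethyne made by dichlorovinyl ether chemistry. Propan-2-ol, KH and trichloroethene (THF) give (E)-1,2-dichloro-1-(propan-2-yloxy)ethene F13. n-BuLi (2.2 equiv, Et2O, −78 °C) followed by methanol gives 2-(ethynyloxy)propane F14. Benzannulation of 11 with F14 under the conditions of step 7 (80 °C, below the temperature at which this ether loses propene) should give methyl 2-[2-hydroxy-6-pentyl-4-(propan-2-yloxy)phenoxy]-4-methoxy-6-pentanoylbenzoate F15. BCl3 (CH2Cl2, −78 → 0 °C) cleaves the isopropyl ether in preference to the methyl ether of ring B, which is not ortho to a carbonyl group, and gives 20.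

**Further compounds**

F1 | step 7 | methyl 2-hydroxy-4-methoxy-6-pentanoylbenzoate | CCCCC(=O)c1cc(OC)cc(O)c1C(=O)OC
F2 | step 7 | methyl 4-methoxy-2-pentanoyl-6-{[(trifluoromethyl)sulfonyl]oxy}benzoate | CCCCC(=O)c1cc(OC)cc(OS(=O)(=O)C(F)(F)F)c1C(=O)OC
F3 | step 7 | 1,3-bis(benzyloxy)-5-pentylbenzene | CCCCCc1cc(OCc2ccccc2)cc(OCc2ccccc2)c1
F4 | step 7 | 2,4-bis(benzyloxy)-6-pentylbenzaldehyde | CCCCCc1cc(OCc2ccccc2)cc(OCc2ccccc2)c1C=O
F5 | step 7 | 2,4-bis(benzyloxy)-6-pentylphenyl formate | CCCCCc1cc(OCc2ccccc2)cc(OCc2ccccc2)c1OC=O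
F6 | step 7 | 2,4-bis(benzyloxy)-6-pentylphenol | CCCCCc1cc(OCc2ccccc2)cc(OCc2ccccc2)c1O
F7 | step 7 | methyl 2-[2,4-bis(benzyloxy)-6-pentylphenoxy]-4-methoxy-6-pentanoylbenzoate | CCCCCc1cc(OCc2ccccc2)cc(OCc2ccccc2)c1Oc1cc(OC)cc(C(=O)CCCC)c1C(=O)OC
F8 | step 5 | methyl 4-methoxy-2-[(2-oxoheptyl)oxy]-6-{[(trifluoromethyl)sulfonyl]oxy}benzoate | CCCCCC(=O)COc1cc(OC)cc(OS(=O)(=O)C(F)(F)F)c1C(=O)OC
F9 | step 5 | methyl 2-{[2-(2-tert-butoxy-2-oxoethylidene)heptyl]oxy}-4-methoxy-6-{[(trifluoromethyl)sulfonyl]oxy}benzoate (E/Z mixture) | CCCCCC(=CC(=O)OC(C)(C)C)COc1cc(OC)cc(OS(=O)(=O)C(F)(F)F)c1C(=O)OC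
F10 | step 5 | methyl 2-{[2-(2-tert-butoxy-2-oxoethylidene)heptyl]oxy}-4-methoxy-6-pentanoylbenzoate (E/Z mixture) | CCCCCC(=CC(=O)OC(C)(C)C)COc1cc(OC)cc(C(=O)CCCC)c1C(=O)OC
F11 | step 5 | 3-{[5-methoxy-2-(methoxycarbonyl)-3-pentanoylphenoxy]methyl}oct-2-enoic acid (E/Z mixture) | CCCCCC(=CC(=O)O)COc1cc(OC)cc(C(=O)CCCC)c1C(=O)OC
F12 | step 5 | 3-{[5-methoxy-2-(methoxycarbonyl)-3-pentanoylphenoxy]methyl}oct-2-enoyl chloride (E/Z mixture) | CCCCCC(=CC(=O)Cl)COc1cc(OC)cc(C(=O)CCCC)c1C(=O)OC
F13 | step 6 | (E)-1,2-dichloro-1-(propan-2-yloxy)ethene | CC(C)O/C(Cl)=C\Cl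
F14 | step 6 | 2-(ethynyloxy)propane | CC(C)OC#C
F15 | step 6 | methyl 2-[2-hydroxy-6-pentyl-4-(propan-2-yloxy)phenoxy]-4-methoxy-6-pentanoylbenzoate | CCCCCc1cc(OC(C)C)cc(O)c1Oc1cc(OC)cc(C(=O)CCCC)c1C(=O)OC
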